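The readings are simulated with constants of no real substance.

6 questions stood before me: the share of target in target plus side product for 5 flasks, and which of them comes out highest.

| setting | oak | maple | cedar | dusk | spring | noon | summer | dawn |
|---|---|---|---|---|---|---|---|---|
| substrate | 0.20 M | 0.28 M | 0.44 M | 0.20 M | 0.20 M | 0.20 M | 0.20 M | 0.20 M (fed, over 12 min) |
| reagent | 0.22 M | 0.22 M | 0.22 M | 0.220 M (fed, over 12 min) | 0.220 M (fed, over 3.0 min) | 0.220 M | 0.220 M (in portions, 2, over 12 min) | 0.220 M |
| remark | run made earlier | run made earlier | run made earlier | all else is in the flask from the start; the feed brings no volume worth counting | all else is in the flask from the start; the feed brings no volume worth counting | everything together at the start | first portion at the start, last at 12 min | all else is in the flask from the start; the feed brings no volume worth counting |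
| time |  |  |  | 15 min | 15 min | 15 min | 15 min | 15 min |

| run | time / min | target / % | side product / % | substrate / % |
|---|---|---|---|---|
| oak | 2.00 | 9 | 12 | 51 |
| oak | 4.00 | 11 | 16 | 32 |
| oak | 6.00 | 16 | 16 | 27 |
| oak | 8.00 | 17 | 17 | 19 |
| oak | 10.0 | 15 | 19 | 12 |
| oak | 12.0 | 19 | 18 | 14 |
| oak | 15.0 | 19 | 21 | 13 |
| maple | 1.33 | 7 | 6 | 56 |
| maple | 2.50 | 9 | 11 | 40 |
| maple | 4.00 | 10 | 12 | 28 |
| maple | 5.00 | 11 | 13 | 25 |
| maple | 6.00 | 13 | 14 | 21 |
| maple | 8.00 | 12 | 15 | 17 |
| maple | 10.0 | 11 | 17 | 11 |
| cedar | 0.500 | 1 | 6 | 73 |
| cedar | 1.33 | 7 | 3 | 46 |
| cedar | 2.50 | 5 | 8 | 35 |
| cedar | 4.00 | 9 | 11 | 25 |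
| cedar | 5.00 | 9 | 10 | 20 |
| cedar | 8.00 | 10 | 9 | 14 |
| cedar | 10.0 | 9 | 12 | 12 |

(readings scatter by 1.5 percentage points)

- the flask that comes out highest in share of target in target plus side product, or "all alike" when all lie within 1.5 percentage points (dusk / spring / noon / summer / dawn / all alike)
- share of target in target plus side product at the end, dusk
- share of target in target plus side product at the end, spring
- share of target in target plus side product at the end, noon
- share of target in target plus side product at the end, summer
- share of target in target plus side product at the end, dawn

- a reading or a percentage of target counts all its forms, free or not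

On the charge, substrate was the limiting reagent, so I kept its books in the oak run, whose recipe is noon's. At 15.0 min the entries read 19% target, 21% side product and 13% substrate, and the remaining 47.0% stood in no peak. That last entry lies outside the share, so I turned to the other two. By 4.00 min oak held 11% target and 16% side product, but from then to 15.0 min target gained 8 percentage points and side product 5 points. With a scatter of 1.5 points per reading this was a lean, and maple's gains of 1 point and 5 points leaned the other way.

Still, I wagered that reagent was the concentration that set the order: side product takes one order more of it than target. I then entered one reagent per target and two per side product, an assumed stoichiometry, so my ledger put oak's reagent spent at 0.0860 M by 4.00 min. On that ledger, the mean of the c(reagent) at the start and at that point was 0.177 M. Multiplying by the early ratio gave c*, the crossover concentration, the c(reagent) at which target and side product form equally fast: 0.122 M. Target over side product formed is then c* over c(reagent).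

Summer starts at 0.110 M, which gives a share of 52.5%, against oak's reading of 47.5%. In dusk the fed total passes that concentration at 6.00 min, so I ranked summer first, dusk second, and dawn beside noon. The forecast gave all alike, with 47% for summer, holding that “Dosing should change the total yield, since low reagent favours the substrate's self-reaction, but not the share”.

Summer gave 57.7%, above dusk at 54.4%, spring at 48.2%, noon at 45.8% and dawn at 45.5%.

    substrate + 2 reagent → side product (k = 0.0490 /M²/s)
    2 substrate → homo dimer (k = 0.0123 /M/s)
    reagent + target ⇌ idle adduct, settled at all times (K = 159 /M)
    substrate + reagent → target (k = 0.00567 /M/s)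

My ledger had no entry for the idle adduct, which holds a second reagent: at 15.0 min noon had lost 0.150 M of reagent, my two entries give 0.118 M, and the idle adduct stood at 0.0322 M. Just before its last portion, summer held 10.7% target and 6.81% side product, a ratio of 1.57, with reagent down to 19.5% of its charge. The mean of the start and that point is 0.0764 M, and c* over it is 1.60. A neighbour of summer charged with 0.055 M of reagent starts at 0.0275 M, where c* gives a share of 81.6%, and that flask gave 83.0%.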